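## Retrosynthetic overview

1. Feature: in the triol ring (ring A: C1 CMe2, C3 CHOH, C5 C(Me)OH) the carbinol carbon C6 lies between the fully substituted C1 and C5. It holds chain carbon C7 on the face of the 5-OH (5-OH/6-OH trans-diaxial, 6-OH cis to 3-OH). The axial C5–O bond and the axial C1 methyl screen that face, so C7 is brought in from O5 itself.
2. C7=C8 is cut first (Wittig) into a C10 ring A aldehyde and a C30 polyenyne phosphonium salt (C8 to C6'). The salt comes from a C15 enyne salt (C11'=C12' Wittig; C6'–C7' Sonogashira on the ring B enol triflate), the C10 dialdehyde and a C5 phosphonate (C11=C12 HWE).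
3. C6–C7 is cut next: an O5–SiMe2–CH2 tether, iodine–lithium exchange and intramolecular addition to the C6 ketone. Tamao–Fleming oxidation then turns Si–C7 into the C7 carbinol.
4. Stereocentres: C5 by catalytic asymmetric epoxidation of ketoisophorone, C3 by 5-OH-directed reduction, C6 by the tether, C3' by enzymatic reduction and hydrogenation of the same starting material.
5. Ring order: both six-membered rings are bought with ketoisophorone. The only rings made are the oxirane (step 1, opened in step 2) and the cis-fused 1,2-oxasilolane (step 7, opened in step 8).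

Key step: step 7

Assumption: the sense of induction in step 1 is taken by analogy with simple 3-alkylcyclohexenones. If the quinine-derived amine gives the mirror-image epoxide, its quinidine-derived pseudoenantiomer is used, and the assignment is checked at the diol stage.

Carotenoid numbering is used for positions. Steps 19 to 24 are run under argon with exclusion of light.

## Route

Step 1
Reactants: 1 ketoisophorone
Product: 2 (1R,6S)-1,3,3-trimethyl-7-oxabicyclo[4.1.0]heptane-2,5-dione (4,5-epoxide; 4S,5R in carotenoid numbering)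
Conditions: 9-amino-9-deoxy-epi-quinine (10 mol %), CF3CO2H (20 mol %), 30% aq H2O2, dioxane, 30 °C
Reagents that add atoms: hydrogen peroxide, OO
Why: Weitz–Scheffer nucleophilic epoxidation under iminium–enamine catalysis by a primary cinchona amine, as established for 3-alkylcyclohex-2-enones: the amine can condense only with the unhindered C3 carbonyl, hydrogen peroxide adds to C5 on the face the catalyst leaves open and the enamine closes the oxirane, so C5 (R) and C4 (S) are set together under catalyst control.

Step 2
Reactants: 2 epoxy dione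
Product: 3 (2R)-2-hydroxy-2,6,6-trimethylcyclohexane-1,4-dione (5R)
Conditions: (PhSe)2, NaBH4, EtOH, 0 °C; AcOH; then 2, 0 °C to rt
Reagents that add atoms: none
Why: Organoselenium reduction of an alpha,beta-epoxy ketone: the selenolate opens the oxirane by SN2 attack at the secondary C4 (alpha to the C3 ketone) rather than at the fully substituted C5, a second selenolate removes selenium to leave the enol, and the C5–O bond with its configuration is never touched, while the acetic acid buffer suppresses loss of water from the aldol.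

Step 3
Reactants: 3 hydroxy dione
Product: 4 (2R,4S)-2,4-dihydroxy-2,6,6-trimethylcyclohexan-1-one (3S,5R; 3-OH trans to 5-OH)
Conditions: Me4NBH(OAc)3, MeCN/AcOH 1:1, −20 °C
Reagents that add atoms: none
Why: Evans–Saksena reduction: the borohydride exchanges an acetate for the axial 5-OH and passes its hydride to the same face of the C3 carbonyl, a face closed to external hydride by the axial C1 methyl, which gives the equatorial 3-OH trans to the 5-OH (3S), while the C6 ketone between two fully substituted carbons is left alone.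

Step 4
Reactants: 4 dihydroxy ketone
Product: 5 (2R,4S)-4-(tert-butyldimethylsilyloxy)-2-hydroxy-2,6,6-trimethylcyclohexan-1-one
Conditions: TBSCl, imidazole, DMF, 0 °C to rt
Reagents that add atoms: tert-butyldimethylsilyl chloride, CC(C)(C)[Si](C)(C)Cl
Why: Standard silyl ether formation in which the equatorial secondary 3-OH reacts far faster than the tertiary 5-OH, which stays free for the tether.

Step 5
Reactants: 5 alpha-ketol; 6 chloro(chloromethyl)dimethylsilane
Product: 7 (2R,4S)-4-(tert-butyldimethylsilyloxy)-2-[(chloromethyl)dimethylsilyloxy]-2,6,6-trimethylcyclohexan-1-one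
Conditions: imidazole, DMAP (cat.), DMF, rt
Reagents that add atoms: none
Why: Silyl ether formation with the small chlorosilane used for silicon-tethered cyclisations; the (chloromethyl)dimethylsilyl group is little larger than trimethylsilyl and should reach the tertiary axial 5-OH under nucleophilic catalysis.

Step 6
Reactants: 7 chloromethylsilyl ether
Product: 8 (2R,4S)-4-(tert-butyldimethylsilyloxy)-2-[(iodomethyl)dimethylsilyloxy]-2,6,6-trimethylcyclohexan-1-one
Conditions: NaI, acetone, reflux, dark
Reagents that add atoms: sodium iodide, [Na+].[I-]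
Why: Finkelstein exchange: SN2 displacement at a halomethylsilane is accelerated by the adjacent silicon, NaCl precipitates from acetone, and the neutral medium leaves both silyl ethers and the ketone untouched.

Step 7
Reactants: 8 iodomethylsilyl ether of the ring ketone
Product: 11 cis-fused oxasilolane (3aR,6S,7aR)-6-(tert-butyldimethylsilyloxy)-2,2,4,4,7a-pentamethyloctahydro-1,2-benzoxasilol-3a-ol (3S,5R,6R; C7 in place; 6-OH free), via silylmethyllithium 9 (not isolated), via lithium alkoxide 10 (not isolated)
Conditions: t-BuLi (2.1 equiv), Et2O/pentane 2:3, high dilution, −100 to −78 °C; AcOH in Et2O, −78 °C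
Reagents that add atoms: none
Why: Proposed new method: t-BuLi should exchange the primary, silicon-activated C–I bond of 8 faster than it can reach a carbonyl group that is walled in by two fully substituted carbons and has no alpha hydrogen, and the second equivalent destroys the t-BuI formed. Silylmethyllithium 9 then adds to C6 in a 5-exo-trig closure (ring C7–Si–O5–C5–C6), which forms the C6–C7 bond and gives lithium alkoxide 10. The closest known reactions are the hydroxymethylation of ketones with (alkoxydimethylsilyl)methyl Grignard reagents and the cyclisation of iodo ketones set off by halogen–lithium exchange, but their combination through an O–Si–C tether on an alpha-ketol is not established. The new stereocentre C6 is controlled by C5, because the short tether reaches the carbonyl carbon only when the O5–C5–C6···C7 torsion is small, that is with O5 axial and C7 arriving on the O5 face, so only the cis-fused ring can form and the 6-OH ends trans to O5 and cis to O3. The step needs facial selectivity against the intrinsic bias of the ketone, which the tether secures, and chemoselectivity for exchange over attack at C=O or Si, which rests on the low temperature, the bulk of t-BuLi and the dilution. Peterson elimination is held back because lithium beta-oxidosilanes eliminate slowly, the five-membered ring keeps the O6–C6–C7–Si torsion far from syn-periplanar, and the alkoxide is protonated before warming.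

Step 8
Reactants: 11 oxasilolane
Product: 12 (1S,2R,4S)-4-(tert-butyldimethylsilyloxy)-1-(hydroxymethyl)-2,6,6-trimethylcyclohexane-1,2-diol
Conditions: 30% H2O2, KF, KHCO3, THF/MeOH 1:1, rt
Reagents that add atoms: hydrogen peroxide, OO
Why: Tamao–Fleming oxidation: the ring silicon already carries the alkoxy ligand needed for activation, C7 migrates from silicon to oxygen without touching C5 or C6, and these mild conditions are the ones that turn beta-hydroxysilanes from silylmethyl Grignard additions into 1,2-diols without Peterson elimination and that a secondary TBS ether tolerates.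

Step 9
Reactants: 12 triol mono-TBS ether
Product: 13 (1S,2R,4S)-4-(tert-butyldimethylsilyloxy)-2,6,6-trimethyl-1,2-bis(trimethylsilyloxy)-1-[(trimethylsilyloxy)methyl]cyclohexane
Conditions: TMSOTf (4 equiv), 2,6-lutidine, CH2Cl2, 0 °C
Reagents that add atoms: trimethylsilyl triflate, C[Si](C)(C)OS(=O)(=O)C(F)(F)F
Why: Exhaustive silylation with a silyl triflate, the standard reagent for hindered tertiary alcohols; the trans-diaxial 5- and 6-OH groups cannot share a cyclic protecting group, so each receives the smallest silyl group to block alpha-ketol rearrangement, retro-aldol cleavage and ylide quenching later.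

Step 10
Reactants: 13 tris(trimethylsilyl) ether
Product: 15 (1R,2R,4S)-4-(tert-butyldimethylsilyloxy)-2,6,6-trimethyl-1,2-bis(trimethylsilyloxy)cyclohexane-1-carbaldehyde (C7 aldehyde), via alkoxysulfonium chloride 14 (not isolated)
Conditions: (COCl)2, DMSO, CH2Cl2, −78 °C; 13, −78 to −40 °C; Et3N, −78 to 0 °C
Reagents that add atoms: none
Why: Swern oxidation applied directly to a silyl ether: chlorodimethylsulfonium chloride is known to displace primary trimethylsilyl ethers selectively, the tertiary TMS ethers and the secondary TBS ether are too hindered to be displaced, and the aldehyde cannot epimerise because C6 bears no hydrogen.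

Step 11
Reactants: 1 ketoisophorone
Product: 16 (6R)-2,2,6-trimethylcyclohexane-1,4-dione (levodione)
Conditions: ene-reductase OYE2, NADP+ (cat.), glucose dehydrogenase, D-glucose, phosphate buffer pH 7, 30 °C
Reagents that add atoms: none
Why: Biocatalytic alkene reduction by an old yellow enzyme, for which ketoisophorone is the benchmark substrate; the flavoenzyme adds the two hydrogens trans across C4'=C5' and sets the methyl-bearing centre as 6R, and prompt extraction limits racemisation in the buffer.

Step 12
Reactants: 16 levodione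
Product: 17 (4R,6R)-4-hydroxy-2,2,6-trimethylcyclohexan-1-one (trans-actinol)
Conditions: H2, Raney Ni, MeOH, rt
Reagents that add atoms: none
Why: Heterogeneous hydrogenation, the established second step of the actinol sequence: only the unhindered carbonyl is reduced and hydrogen arrives from the side away from the axial methyl of the CMe2 group, which gives mainly the trans alcohol and sets C3' (R) under control of the centre made in step 11, the minor cis isomer being removed by chromatography.

Step 13
Reactants: 17 actinol
Product: 18 (4R,6R)-4-(tert-butyldiphenylsilyloxy)-2,2,6-trimethylcyclohexan-1-one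
Conditions: TBDPSCl, imidazole, DMF, rt to 40 °C
Reagents that add atoms: tert-butyldiphenylsilyl chloride, CC(C)(C)[Si](Cl)(c1ccccc1)c1ccccc1
Why: Standard silylation; the tert-butyldiphenylsilyl ether is chosen because it withstands the mildly acidic phosphonium salt formation of step 22 and still leaves with fluoride at the end.

Step 14
Reactants: 18 silylated actinol
Product: 20 (R)-4-(tert-butyldiphenylsilyloxy)-2,6,6-trimethylcyclohex-1-en-1-yl triflate, via lithium enolate 19 (not isolated)
Conditions: LiN(i-Pr)2, THF, −78 °C; PhNTf2, −78 °C to rt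
Reagents that add atoms: N-phenylbis(trifluoromethanesulfonimide), O=S(=O)(N(c1ccccc1)S(=O)(=O)C(F)(F)F)C(F)(F)F
Why: Enolate O-triflation: the ketone has a single alpha hydrogen, so only the tetrasubstituted C5'=C6' enolate can form and it is trapped on oxygen, the C5' centre being erased on purpose while C3' is untouched.

Step 15
Reactants: 20 enol triflate; 21 (E)-3-methylpent-2-en-4-yn-1-ol
Product: 22 (E)-5-[(R)-4-(tert-butyldiphenylsilyloxy)-2,6,6-trimethylcyclohex-1-en-1-yl]-3-methylpent-2-en-4-yn-1-ol
Conditions: Pd(PPh3)4 (5 mol %), CuI (10 mol %), i-Pr2NH, DMF, rt to 50 °C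
Reagents that add atoms: none
Why: Sonogashira coupling of an enol triflate with a terminal alkyne forms C6'–C7'; the free allylic alcohol is tolerated and the E geometry of C9'=C10' comes unchanged from the commercial enynol.

Step 16
Reactants: 22 C15 enynol
Product: 24 C15 enynyl triphenylphosphonium bromide (P on C11'; 9'E; 3'R), via allylic bromide 23 (not isolated)
Conditions: CBr4, PPh3, CH2Cl2, 0 °C; then PPh3, EtOAc, rt
Reagents that add atoms: carbon tetrabromide, BrC(Br)(Br)Br; triphenylphosphine, c1ccc(cc1)P(c1ccccc1)c1ccccc1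
Why: Appel bromination followed by SN2 quaternisation of PPh3: both are neutral displacements at the primary C11', so no allyl cation arises that could scramble the C9'=C10' geometry, and the silyl ether is untouched.

Step 17
Reactants: 25 ethyl tiglate
Product: 26 ethyl (E)-4-bromo-2-methylbut-2-enoate
Conditions: NBS, AIBN (cat.), PhCF3, reflux
Reagents that add atoms: N-bromosuccinimide, O=C1CCC(=O)N1Br
Why: Wohl–Ziegler allylic bromination, the usual entry to gamma-bromotiglates: the delocalised radical is brominated mainly at the terminal methyl group and the more stable E ester geometry is kept.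

Step 18
Reactants: 26 bromotiglate
Product: 27 ethyl (E)-4-(diethoxyphosphoryl)-2-methylbut-2-enoate
Conditions: P(OEt)3, neat, 120 °C
Reagents that add atoms: triethyl phosphite, CCOP(OCC)OCC
Why: Michaelis–Arbuzov reaction of a primary allylic bromide, driven by loss of volatile bromoethane.

Step 19
Reactants: 27 C5 phosphonate; 28 2,7-dimethylocta-2,4,6-trienedial
Product: 30 ethyl (2E,4E,6E,8E,10E)-2,6,11-trimethyl-12-oxododeca-2,4,6,8,10-pentaenoate (C8 ester to C12' aldehyde), via lithiated phosphonate 29 (not isolated)
Conditions: LiN(SiMe3)2, THF, −78 °C; 28 (3 equiv), −78 to 0 °C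
Reagents that add atoms: none
Why: Horner–Wadsworth–Emmons olefination with a vinylogous phosphonoacetate forms C11=C12 with the E selectivity typical of stabilised phosphonate anions, and the excess of symmetrical dialdehyde together with the lower electrophilicity of the extended product aldehyde holds the reaction at mono-olefination.

Step 20
Reactants: 24 C15 phosphonium bromide; 30 C15 aldehyde ester
Product: 32 C30 ethyl ester (all-E; C8 CO2Et through C7'≡C8' to ring B; 3'R OTBDPS), via C15 ylide 31 (not isolated)
Conditions: NaN(SiMe3)2, THF, −78 to 0 °C; 30, −78 °C to rt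
Reagents that add atoms: none
Why: Wittig olefination of the classical C15-salt-plus-polyenal type forms C11'=C12'; the conjugated ylide should give mainly the E alkene, the hindered 11'Z isomer is removed by chromatography or crystallisation without equilibrating conditions that would endanger the 9'E bond, and the ester is inert to the ylide.

Step 21
Reactants: 32 C30 ester
Product: 33 C30 allylic alcohol (C8 CH2OH)
Conditions: i-Bu2AlH (2.5 equiv), CH2Cl2, −78 °C
Reagents that add atoms: none
Why: Reduction of a conjugated ester with i-Bu2AlH at low temperature proceeds in 1,2 fashion only and leaves polyene, alkyne and silyl ether untouched.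

Step 22
Reactants: 33 C30 alcohol
Product: 34 C30 polyenynyl triphenylphosphonium bromide (P on C8)
Conditions: PPh3·HBr, CH2Cl2/MeOH, 0 °C to rt
Reagents that add atoms: triphenylphosphine hydrobromide, [Br-].c1ccc(cc1)[PH+](c1ccccc1)c1ccccc1
Why: Direct phosphonium salt formation from a polyenylic alcohol, as practised for retinol: loss of water gives a long delocalised cation that PPh3 captures at the unhindered terminal C8, the only site that keeps the whole chromophore conjugated, and the TBDPS ether withstands the mild acid.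

Step 23
Reactants: 34 C30 phosphonium bromide; 15 ring A aldehyde
Product: 36 fully silylated tetrol (3-OTBS; 5,6-bis-OTMS; 3'-OTBDPS; all-E), via C30 ylide 35 (not isolated)
Conditions: NaN(SiMe3)2, THF, −78 to 0 °C; 15, −78 °C to rt
Reagents that add atoms: none
Why: Wittig olefination with a conjugated ylide forms C7=C8: aldehyde 15 cannot enolise and is activated by its alpha-silyloxy group, and the late, flat transition state of such ylides together with the clash that a Z alkene would create between the fully substituted C6 and the C9 methyl branch should favour the 7E alkene, any 7Z isomer being removed by chromatography.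

Step 24
Reactants: 36 silylated tetrol
Product: 37 target, (3S,5R,6R,3'R)-7',8'-didehydro-5,6-dihydro-beta,beta-carotene-3,5,6,3'-tetrol
Conditions: Bu4NF, AcOH, THF, rt
Reagents that add atoms: none
Why: Fluoride-induced desilylation removes the two TMS groups, the TBS group and the TBDPS group in one operation, and the buffered non-acidic medium avoids ionisation of the allylic tertiary 6-OH and leaves all stereocentres and alkene geometries as they are.

## Compound list

1 | ketoisophorone | CC1=CC(=O)CC(C)(C)C1=O | starting material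
2 | (1R,6S)-1,3,3-trimethyl-7-oxabicyclo[4.1.0]heptane-2,5-dione | O=C1C(C)(C)CC(=O)[C@H]2O[C@@]12C | intermediate
3 | (2R)-2-hydroxy-2,6,6-trimethylcyclohexane-1,4-dione | O=C1C(C)(C)CC(=O)C[C@@]1(C)O | intermediate
4 | (2R,4S)-2,4-dihydroxy-2,6,6-trimethylcyclohexan-1-one | O=C1C(C)(C)C[C@H](O)C[C@@]1(C)O | intermediate
5 | (2R,4S)-4-(TBSO)-2-hydroxy-2,6,6-trimethylcyclohexan-1-one | O=C1C(C)(C)C[C@H](O[Si](C)(C)C(C)(C)C)C[C@@]1(C)O | intermediate
6 | chloro(chloromethyl)dimethylsilane | C[Si](C)(Cl)CCl | starting material
7 | O5 (chloromethyl)dimethylsilyl ether of 5 | O=C1C(C)(C)C[C@H](O[Si](C)(C)C(C)(C)C)C[C@@]1(C)O[Si](C)(C)CCl | intermediate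
8 | O5 (iodomethyl)dimethylsilyl ether of 5 (key-step precursor) | O=C1C(C)(C)C[C@H](O[Si](C)(C)C(C)(C)C)C[C@@]1(C)O[Si](C)(C)CI | intermediate
9 | silylmethyllithium from 8 | O=C1C(C)(C)C[C@H](O[Si](C)(C)C(C)(C)C)C[C@@]1(C)O[Si](C)(C)C[Li] | intermediate
10 | lithium alkoxide of 11 | C1[C@@]2(O[Li])C(C)(C)C[C@H](O[Si](C)(C)C(C)(C)C)C[C@@]2(C)O[Si]1(C)C | intermediate
11 | cis-fused oxasilolane, 6-OH free (key-step product) | C1[C@@]2(O)C(C)(C)C[C@H](O[Si](C)(C)C(C)(C)C)C[C@@]2(C)O[Si]1(C)C | intermediate
12 | (1S,2R,4S)-4-(TBSO)-1-(hydroxymethyl)-2,6,6-trimethylcyclohexane-1,2-diol | OC[C@@]1(O)C(C)(C)C[C@H](O[Si](C)(C)C(C)(C)C)C[C@@]1(C)O | intermediate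
13 | tris(trimethylsilyl) ether of 12 | C[Si](C)(C)OC[C@@]1(O[Si](C)(C)C)C(C)(C)C[C@H](O[Si](C)(C)C(C)(C)C)C[C@@]1(C)O[Si](C)(C)C | intermediate
14 | C7 alkoxydimethylsulfonium chloride | C[S+](C)OC[C@@]1(O[Si](C)(C)C)C(C)(C)C[C@H](O[Si](C)(C)C(C)(C)C)C[C@@]1(C)O[Si](C)(C)C.[Cl-] | intermediate
15 | (1R,2R,4S)-4-(TBSO)-2,6,6-trimethyl-1,2-bis(TMSO)cyclohexane-1-carbaldehyde | O=C[C@@]1(O[Si](C)(C)C)C(C)(C)C[C@H](O[Si](C)(C)C(C)(C)C)C[C@@]1(C)O[Si](C)(C)C | intermediate
16 | (6R)-2,2,6-trimethylcyclohexane-1,4-dione | C[C@@H]1CC(=O)CC(C)(C)C1=O | intermediate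
17 | (4R,6R)-4-hydroxy-2,2,6-trimethylcyclohexan-1-one | C[C@@H]1C[C@@H](O)CC(C)(C)C1=O | intermediate
18 | (4R,6R)-4-(TBDPSO)-2,2,6-trimethylcyclohexan-1-one | C[C@@H]1C[C@@H](O[Si](c2ccccc2)(c2ccccc2)C(C)(C)C)CC(C)(C)C1=O | intermediate
19 | lithium enolate of 18 | CC1=C(O[Li])C(C)(C)C[C@H](O[Si](c2ccccc2)(c2ccccc2)C(C)(C)C)C1 | intermediate
20 | (R)-4-(TBDPSO)-2,6,6-trimethylcyclohex-1-en-1-yl triflate | CC1=C(OS(=O)(=O)C(F)(F)F)C(C)(C)C[C@H](O[Si](c2ccccc2)(c2ccccc2)C(C)(C)C)C1 | intermediate
21 | (E)-3-methylpent-2-en-4-yn-1-ol | C#C/C(C)=C/CO | starting material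
22 | C15 enynol | CC1=C(C#C/C(C)=C/CO)C(C)(C)C[C@H](O[Si](c2ccccc2)(c2ccccc2)C(C)(C)C)C1 | intermediate
23 | C15 allylic bromide | CC1=C(C#C/C(C)=C/CBr)C(C)(C)C[C@H](O[Si](c2ccccc2)(c2ccccc2)C(C)(C)C)C1 | intermediate
24 | C15 enynyl triphenylphosphonium bromide | CC1=C(C#C/C(C)=C/C[P+](c2ccccc2)(c2ccccc2)c2ccccc2)C(C)(C)C[C@H](O[Si](c2ccccc2)(c2ccccc2)C(C)(C)C)C1.[Br-] | intermediate
25 | ethyl tiglate | CCOC(=O)/C(C)=C/C | starting material
26 | ethyl (E)-4-bromo-2-methylbut-2-enoate | CCOC(=O)/C(C)=C/CBr | intermediate
27 | ethyl (E)-4-(diethoxyphosphoryl)-2-methylbut-2-enoate | CCOC(=O)/C(C)=C/CP(=O)(OCC)OCC | intermediate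
28 | 2,7-dimethylocta-2,4,6-trienedial | O=C/C(C)=C/C=C/C=C(C)/C=O | starting material
29 | lithiated phosphonate from 27 | CCOC(=O)/C(C)=C/[CH-]P(=O)(OCC)OCC.[Li+] | intermediate
30 | ethyl (2E,4E,6E,8E,10E)-2,6,11-trimethyl-12-oxododeca-2,4,6,8,10-pentaenoate | CCOC(=O)/C(C)=C/C=C/C(C)=C/C=C/C=C(C)/C=O | intermediate
31 | C15 ylide from 24 | CC1=C(C#C/C(C)=C/C=P(c2ccccc2)(c2ccccc2)c2ccccc2)C(C)(C)C[C@H](O[Si](c2ccccc2)(c2ccccc2)C(C)(C)C)C1 | intermediate
32 | C30 ethyl ester | CC1=C(C#C/C(C)=C/C=C/C(C)=C/C=C/C=C(C)/C=C/C=C(C)/C(=O)OCC)C(C)(C)C[C@H](O[Si](c2ccccc2)(c2ccccc2)C(C)(C)C)C1 | intermediate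
33 | C30 allylic alcohol | CC1=C(C#C/C(C)=C/C=C/C(C)=C/C=C/C=C(C)/C=C/C=C(C)/CO)C(C)(C)C[C@H](O[Si](c2ccccc2)(c2ccccc2)C(C)(C)C)C1 | intermediate
34 | C30 triphenylphosphonium bromide | CC1=C(C#C/C(C)=C/C=C/C(C)=C/C=C/C=C(C)/C=C/C=C(C)/C[P+](c2ccccc2)(c2ccccc2)c2ccccc2)C(C)(C)C[C@H](O[Si](c2ccccc2)(c2ccccc2)C(C)(C)C)C1.[Br-] | intermediate
35 | C30 ylide from 34 | CC1=C(C#C/C(C)=C/C=C/C(C)=C/C=C/C=C(C)/C=C/C=C(C)/C=P(c2ccccc2)(c2ccccc2)c2ccccc2)C(C)(C)C[C@H](O[Si](c2ccccc2)(c2ccccc2)C(C)(C)C)C1 | intermediate
36 | fully silylated tetrol | CC1=C(C#C/C(C)=C/C=C/C(C)=C/C=C/C=C(C)/C=C/C=C(C)/C=C/[C@@]2(O[Si](C)(C)C)C(C)(C)C[C@H](O[Si](C)(C)C(C)(C)C)C[C@@]2(C)O[Si](C)(C)C)C(C)(C)C[C@H](O[Si](c3ccccc3)(c3ccccc3)C(C)(C)C)C1 | intermediate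
37 | (3S,5R,6R,3'R)-7',8'-didehydro-5,6-dihydro-beta,beta-carotene-3,5,6,3'-tetrol | CC1=C(C#C/C(C)=C/C=C/C(C)=C/C=C/C=C(C)/C=C/C=C(C)/C=C/[C@@]2(O)C(C)(C)C[C@H](O)C[C@@]2(C)O)C(C)(C)C[C@H](O)C1 | target

## Step count and risks

Total step count: 24. Longest linear sequence: 12 steps (steps 1 to 10, 23 and 24).

**Step 7 (new method).**
- What may go wrong:
  - t-BuLi may attack silicon or the carbonyl group before the exchange is complete.
  - The carbanion may be protonated or transfer silicon intermolecularly, because closure onto so crowded a ketone is slow.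
  - Silanolate may be lost by Peterson elimination on warming or on contact with acid during isolation.
- Fallback, from 5 back to 13, by known chemistry that turns the same facial bias to advantage by delivering oxygen instead of carbon:
  - The 5-OH of 5 is capped (TMSOTf, 2,6-lutidine) to give the 5-O-trimethylsilyl ketone F1.
  - Petasis methylenation (Cp2TiMe2, toluene, 80 °C) gives the exocyclic C6=C7 alkene F2.
  - Upjohn dihydroxylation (OsO4 cat., N-methylmorpholine N-oxide, acetone/water) should approach from the face remote from the axial O5 and the axial C1 methyl. O6 then ends trans to O5 and C7 cis to it, giving the 6,7-diol F3.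
  - TMSOTf with 2,6-lutidine converts F3 into 13.

**Step 23.**
- What may go wrong: sluggish addition of a strongly delocalised ylide to a neopentyl-type aldehyde, poor E/Z selectivity at C7=C8, decay of the ylide, or geometric scrambling carried over from the cationic salt formation of step 22.
- Fallback, from 15, 24 and 28 back to 36, which moves the last union to C11=C12 and makes C7=C8 with a small, E-selective phosphonate:
  - Horner–Wadsworth–Emmons reaction of 15 with commercial triethyl 3-methyl-4-phosphonocrotonate (LiN(SiMe3)2, THF) gives the C15 dienoate F4.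
  - i-Bu2AlH gives the C15 dienol F5, and MnO2 gives the C15 dienal F6.
  - In parallel, the ylide from 24 is condensed with an excess of 28 to give the C25 aldehyde F7.
  - NaBH4 gives the C25 alcohol F8, and PPh3·HBr gives the C25 phosphonium bromide F9.
  - Wittig reaction of F9 (NaN(SiMe3)2) with F6 gives 36.

**Step 1.**
- What may go wrong: low enantioselectivity through uncatalysed background epoxidation of the very electrophilic enedione, slow iminium formation, or oxidative cleavage.
- Fallback, from 1 back to 5, which sets C3 first by a reaction known for this very substrate and relays it to C5: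
  - Noyori-type asymmetric transfer hydrogenation of 1 (RuCl(p-cymene)(TsDPEN) with the ligand enantiomer that gives the 4S alcohol, HCO2H/Et3N) reduces only the unhindered carbonyl to (4S)-4-hydroxy-2,6,6-trimethylcyclohex-2-en-1-one F10.
  - TBSCl with imidazole gives the silyl ether F11.
  - Weitz–Scheffer epoxidation (t-BuOOH, benzyltrimethylammonium hydroxide, THF, 0 °C) takes place anti to the neighbouring silyloxy group and gives the 4,5-epoxy ketone F12.
  - LiBHEt3 reduces the ketone and opens the oxirane at the secondary C4, the site favoured both sterically and by the Fürst–Plattner rule. This gives the 5,6-diol F13 as a mixture at C6.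
  - Parikh–Doering oxidation (SO3·pyridine, DMSO, Et3N) of the secondary 6-OH gives 5.

## Further compounds

F1 | step 7 | 5-O-trimethylsilyl ketone | O=C1C(C)(C)C[C@H](O[Si](C)(C)C(C)(C)C)C[C@@]1(C)O[Si](C)(C)C
F2 | step 7 | exocyclic C6=C7 alkene | C=C1C(C)(C)C[C@H](O[Si](C)(C)C(C)(C)C)C[C@@]1(C)O[Si](C)(C)C
F3 | step 7 | 6,7-diol with 5-OTMS | OC[C@@]1(O)C(C)(C)C[C@H](O[Si](C)(C)C(C)(C)C)C[C@@]1(C)O[Si](C)(C)C
F4 | step 23 | C15 dienoate (7E,9E) | CCOC(=O)/C=C(C)/C=C/[C@@]1(O[Si](C)(C)C)C(C)(C)C[C@H](O[Si](C)(C)C(C)(C)C)C[C@@]1(C)O[Si](C)(C)C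
F5 | step 23 | C15 dienol | OC/C=C(C)/C=C/[C@@]1(O[Si](C)(C)C)C(C)(C)C[C@H](O[Si](C)(C)C(C)(C)C)C[C@@]1(C)O[Si](C)(C)C
F6 | step 23 | C15 dienal | O=C/C=C(C)/C=C/[C@@]1(O[Si](C)(C)C)C(C)(C)C[C@H](O[Si](C)(C)C(C)(C)C)C[C@@]1(C)O[Si](C)(C)C
F7 | step 23 | C25 aldehyde | CC1=C(C#C/C(C)=C/C=C/C(C)=C/C=C/C=C(C)/C=O)C(C)(C)C[C@H](O[Si](c2ccccc2)(c2ccccc2)C(C)(C)C)C1
F8 | step 23 | C25 alcohol | CC1=C(C#C/C(C)=C/C=C/C(C)=C/C=C/C=C(C)/CO)C(C)(C)C[C@H](O[Si](c2ccccc2)(c2ccccc2)C(C)(C)C)C1
F9 | step 23 | C25 triphenylphosphonium bromide | CC1=C(C#C/C(C)=C/C=C/C(C)=C/C=C/C=C(C)/C[P+](c2ccccc2)(c2ccccc2)c2ccccc2)C(C)(C)C[C@H](O[Si](c2ccccc2)(c2ccccc2)C(C)(C)C)C1.[Br-]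
F10 | step 1 | (4S)-4-hydroxy-2,6,6-trimethylcyclohex-2-en-1-one | O=C1C(C)(C)C[C@H](O)C=C1C
F11 | step 1 | TBS ether of F10 | O=C1C(C)(C)C[C@H](O[Si](C)(C)C(C)(C)C)C=C1C
F12 | step 1 | 4,5-epoxy ketone, oxirane anti to 3-OTBS | O=C1C(C)(C)C[C@H](O[Si](C)(C)C(C)(C)C)[C@H]2O[C@@]12C
F13 | step 1 | 5,6-diol, mixture at C6 | OC1C(C)(C)C[C@H](O[Si](C)(C)C(C)(C)C)C[C@@]1(C)O
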